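I choose to compare these flasks not by clock time but by the catalyst dose D, the charged free catalyst multiplied by the time. West has 2.00 mM·h and south-east has 2.00 mM·h.

all flasks: substrate 0.20 M
- alpha: coupling partner 0.24 M; free catalyst 0.46 mM; temperature 75 °C; run made earlier
- beta: coupling partner 0.24 M; free catalyst 0.91 mM; temperature 86 °C; run made earlier
- gamma: coupling partner 0.24 M; free catalyst 1.4 mM; temperature 75 °C; run made earlier
- west: coupling partner 0.240 M; free catalyst 2.0 mM; temperature 80 °C; time 1.0 h
- south-east: coupling partner 0.240 M; free catalyst 0.50 mM; temperature 80 °C; time 4.0 h

| run | time / min | target / % |
|---|---|---|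
| alpha | 2.50 | 0.1 |
| alpha | 6.00 | 1.0 |
| alpha | 12.0 | 1.0 |
| alpha | 30.0 | 2.4 |
| beta | 4.00 | 1.3 |
| beta | 10.0 | 4.9 |
| beta | 20.0 | 9.2 |
| beta | 30.0 | 13.9 |
| gamma | 8.00 | 1.9 |
| gamma | 15.0 | 4.9 |
| gamma | 25.0 | 7.2 |
| gamma | 30.0 | 8.8 |

(standard deviation of a reading: 0.3 percentage points)

- the flask that ends with the higher amount of target, in percent of the substrate charged, or "neither" when 2 percentage points or less lies between them (west / south-east / neither)
- final target, as a percentage of the substrate charged, in west
- final target, as a percentage of the substrate charged, in south-east

- what was read earlier has a scatter of 0.3 percentage points, one standard deviation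
- steps that have been proposed: substrate + free catalyst -> catalyst intermediate A; coupling partner + catalyst intermediate A -> catalyst intermediate B; catalyst intermediate B -> by-product + catalyst intermediate C; catalyst intermediate C -> catalyst intermediate D; catalyst intermediate D -> free catalyst + target

If each catalyst molecule turns over at a pace set by the substrate, the coupling partner and the temperature, and west and south-east match in all of those, their target should follow D. The runs can test this. Alpha at 30.0 min has 13.8 mM·min, and gamma at 8.00 min has 11.2 mM·min, a ratio of 1.23. Their targets, 2.4% and 1.9%, stand in a ratio of 1.26, which is a reading with its scatter.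

Now I turn the question round: what would put more than 2 percentage points between the flasks? An induction period (lag) fixed at τ minutes would take the share τ/t from each flask, and that share is larger in west than in south-east. For the size of the target I take the slopes per mM of gamma and beta, at 75 °C and 86 °C. Their geometric mean serves for 80 °C, which lies near the middle, and a straight line then gives 41.4% in each of the two flasks. The gap reaches the margin at τ = 3.86 min. Gamma's first and last readings, taken at 75 °C, extrapolate to a lag of 1.94 min, about half of that, and by my estimate a lag of that size puts west behind south-east by 1 point. So I say neither.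

The forecast says neither, with 35% (27% to 43%) in west and 33% (24% to 41%) in south-east, lower than my straight line, holding that “the rate is roughly first order in catalyst”.

West ends at 36.1% and south-east at 36.3%, so the answer is neither.

    substrate + free catalyst → catalyst intermediate A (k = 0.150 /M/s, Ea = 62.0 kJ/mol)
    coupling partner + catalyst intermediate A → catalyst intermediate B (k = 6.50 /M/s, Ea = 61.0 kJ/mol)
    catalyst intermediate B → by-product + catalyst intermediate C (k = 0.0380 /s, Ea = 93.0 kJ/mol)
    catalyst intermediate C → catalyst intermediate D (k = 0.0340 /s, Ea = 89.0 kJ/mol)
    catalyst intermediate D → free catalyst + target (k = 0.970 /s, Ea = 73.0 kJ/mol)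
    (constants at 80 °C)

At a dose of 1.00 mM·h, west holds 18.7% of target at 0.500 h, and south-east holds 19.0% of target at 2.00 h. A neighbouring flask keeps west's D of 2.00 mM·h but charges 0.12 M of substrate. If that dose made the same amount of target as in west, the neighbouring flask would reach 60.1%, and if the percentage held, 36.1%. The neighbouring flask gives 45.1% of target, with 54% of its substrate left.

The readings were generated by integration for substances that don't exist; noise was put on by code.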